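**Assumption:** the target has no stereocentre and is achiral, so "single enantiomer" is read as the single geometric isomer drawn, with a (Z)-styryl carbinol and an (E)-enone. These are the only stereo-elements to control.

## Retrosynthetic overview
1. Final step: remove two O-allyl groups under near-neutral Pd(0) conditions. The whole route avoids acid because the (Z)-o-hydroxystyryl tertiary carbinol cyclodehydrates to a 2,2-dimethylchromene in acid.
2. Disconnect the enone Cα=Cβ (Claisen–Schmidt, sets E) to an A-ring acetophenone and 4-(allyloxy)benzaldehyde.
3. Disconnect the A-ring C3'–vinyl bond (new reaction) to free 2',4'-dihydroxy-6'-methoxyacetophenone (C–H partner) and (Z)-4-iodo-2-methylbut-3-en-2-ol. The Z geometry is transferred from the iodide.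
4. The Z-iodide comes from ethyl (Z)-3-iodoacrylate and 2 MeMgBr.
5. No ring is formed. Both benzene rings are purchased.

## Route

**Step 1**
Reactants: 1 ethyl (Z)-3-iodoacrylate
Product: 3 (Z)-4-iodo-2-methylbut-3-en-2-ol
Conditions: MeMgBr (2.5 equiv), Et2O, −78 → 0 °C, dark; sat. aq NH4Cl
Reagents that add atoms: 2 methylmagnesium bromide, C[Mg]Br (two CH3)
Why: Double Grignard addition to an ester. MeMgBr does not undergo I/Mg exchange or conjugate addition at low temperature, so the pre-set Z C=C is carried through unchanged.

**Step 2 (key new step)**
Reactants: 3 (Z)-4-iodo-2-methylbut-3-en-2-ol (1.0 equiv); 4 2',4'-dihydroxy-6'-methoxyacetophenone (1.5 equiv, excess recovered)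
Product: 5 1-{2,4-dihydroxy-3-[(1Z)-3-hydroxy-3-methylbut-1-enyl]-6-methoxyphenyl}ethanone
Conditions: Pd(OAc)2 (5 mol %), 2-(di-tert-butylphosphino)-2'-methylbiphenyl (10 mol %), K3PO4 (3 equiv), degassed dioxane/t-AmOH 4:1, 60 °C, dark; pH 7 phosphate work-up; Et3N-washed SiO2
Reagents that add atoms: none (all heavy atoms come from 3 and 4; HI is lost)
Why: Proposed new method: Pd(0)-catalysed, stereoretentive C3–H alkenylation of an unprotected acylphloroglucinol acting as a masked cyclic 1,3-diketone enolate; oxidative addition of the Z-iodide proceeds with retention, and the neighbouring tertiary OH/alkoxide clips onto Pd as a five-membered C,O-chelate that locks Z; proton transfer from phenol 4 opens the chelate and places the aryloxide on Pd; the aryloxide slips from O to its C3-bound dienone tautomer, because C3 is the only ring carbon flanked by two ionisable oxygens and so resembles a β-diketonate carbon, whereas C5 has only one and the acetyl CH3 is not deprotonated by K3PO4; C–C reductive elimination and re-aromatising tautomerisation then give 5; C–O reductive elimination is disfavoured because the aryloxide is an electron-poor vinylogous carboxylate that is H-bonded to the pendant OH; the closest known reaction types are Pd-catalysed α-arylation/α-alkenylation of ketone and cyclic 1,3-diketone enolates and Pd-catalysed ortho-C (dearomative) arylation of phenoxides/naphthoxides; intermolecular ring C–H alkenylation of a phenol with a Z-alkenyl halide has not been shown.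

**Step 3**
Reactants: 5
Product: 7 1-{4-(allyloxy)-2-hydroxy-3-[(1Z)-3-hydroxy-3-methylbut-1-enyl]-6-methoxyphenyl}ethanone
Conditions: allyl bromide (1.1 equiv), K2CO3 (1.5 equiv), acetone, 45 °C, 6 h
Reagents that add atoms: 6 allyl bromide, C=CCBr
Why: Williamson etherification. The 2-OH is hydrogen-bonded to the acetyl C=O and hindered, and the tertiary OH is not ionised by K2CO3, so only the acidic 4-OH reacts. The basic medium leaves the Z-carbinol untouched.

**Step 4**
Reactants: 7; 8 4-(allyloxy)benzaldehyde (1.2 equiv)
Product: 9 (2E)-1-{4-(allyloxy)-2-hydroxy-3-[(1Z)-3-hydroxy-3-methylbut-1-enyl]-6-methoxyphenyl}-3-[4-(allyloxy)phenyl]prop-2-en-1-one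
Conditions: KOH (50 % aq, 15 equiv), EtOH, 0 °C → rt, 36 h, N2, dark; pour into cold pH 6.5–7 phosphate buffer
Reagents that add atoms: none (all heavy atoms come from 7 and 8; H2O is lost)
Why: Claisen–Schmidt condensation, the standard 2'-hydroxy-4',6'-dialkoxychalcone synthesis. E1cB dehydration gives the thermodynamic E-enone. Aryl allyl ethers, the tertiary alcohol and the Z-alkene are inert to hydroxide, and in strong base the open chalcone phenoxide is favoured over the flavanone.

**Step 5**
Reactants: 9
Product: 10 target
Conditions: Pd(PPh3)4 (5 mol %), morpholine (6 equiv), THF, rt, 1–2 h, dark; pH 7 buffer wash; Sephadex LH-20 (MeOH)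
Reagents that add atoms: none
Why: Tsuji–Trost-type deallylation. Both allyl ethers sit on carbonyl-conjugated phenols, which are good leaving groups, and excess morpholine traps the π-allyl. The unactivated tertiary allylic alcohol is not ionised by Pd(0) without acid. The mild, short, acid-free conditions avoid chromene formation, flavanone cyclisation and any change to either alkene geometry.

## Compound list
1 | ethyl (Z)-3-iodoacrylate | CCOC(=O)/C=C\I | starting material
2 | methylmagnesium bromide | C[Mg]Br | starting material (reagent)
3 | (Z)-4-iodo-2-methylbut-3-en-2-ol | CC(C)(O)/C=C\I | intermediate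
4 | 2',4'-dihydroxy-6'-methoxyacetophenone | CC(=O)c1c(O)cc(O)cc1OC | starting material
5 | 1-{2,4-dihydroxy-3-[(1Z)-3-hydroxy-3-methylbut-1-enyl]-6-methoxyphenyl}ethanone | COc1cc(O)c(/C=C\C(C)(C)O)c(O)c1C(C)=O | intermediate
6 | allyl bromide | C=CCBr | starting material (reagent)
7 | 1-{4-(allyloxy)-2-hydroxy-3-[(1Z)-3-hydroxy-3-methylbut-1-enyl]-6-methoxyphenyl}ethanone | COc1cc(OCC=C)c(/C=C\C(C)(C)O)c(O)c1C(C)=O | intermediate
8 | 4-(allyloxy)benzaldehyde | C=CCOc1ccc(C=O)cc1 | starting material
9 | 4,4'-di-O-allyl derivative of the target (2E, 1''Z) | COc1cc(OCC=C)c(/C=C\C(C)(C)O)c(O)c1C(=O)/C=C/c1ccc(OCC=C)cc1 | intermediate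
10 | (2E)-1-{2,4-dihydroxy-3-[(1Z)-3-hydroxy-3-methylbut-1-enyl]-6-methoxyphenyl}-3-(4-hydroxyphenyl)prop-2-en-1-one | COc1cc(O)c(/C=C\C(C)(C)O)c(O)c1C(=O)/C=C/c1ccc(O)cc1 | target

## Summary
Total steps: 5. Longest linear sequence: 5 (1 → 3 → 5 → 7 → 9 → 10).

**Steps most likely to fail**
1. **Step 2 (new C–H alkenylation).**
   - Risks: O-vinylation, reaction at C5, an unreactive κ2-O,O acylphenoxide–Pd resting state, and loss of HI from 3.
   - Fallback (known chemistry only): iodinate 4 at C3 with NIS, then protect as the bis-TBS ether. Carry out a Sonogashira coupling with 2-methylbut-3-yn-2-ol (PdCl2(PPh3)2/CuI/Et3N), then Lindlar/quinoline semihydrogenation to the Z-alkene. TBAF/AcOH then rejoins the route at 5.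
2. **Step 5 (final deallylation).**
   - Risks: amine-promoted flavanone closure or aza-Michael addition, C-allylation of the freed phloroglucinol ring, and Pd-mediated ionisation of the carbinol to the chromene or the E-isomer.
   - Fallback: change the protecting-group strategy. Use aryl TBS ethers (TBSCl on 5; 4-(TBSO)benzaldehyde) with the tertiary OH as its TES ether. Build the enone under non-hydrolytic conditions and finish with buffered fluoride (TBAF/AcOH, 0 °C).
3. **Step 4 (Claisen–Schmidt on the hindered, sensitive ketone).**
   - Risks: slow condensation, and flavanone or decomposition products over a long time in base.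
   - Fallback: replace the one-pot thermodynamic condensation with a stepwise kinetic sequence. Treat 7 with LiHMDS (3.2 equiv, THF, −78 °C) and add 8 to give the isolable β-hydroxy ketone. Acetylate the secondary benzylic OH selectively and eliminate with DBU (E1cB) to the E-enone. Any aryl acetate is removed with K2CO3/MeOH.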